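**Retrosynthetic overview**

1. Target 27 ← mild acid hydrolysis of bridged acetonide 26 ← intramolecular SNAr of 25, in which the O5 alkoxide attacks C7'–F and closes the 1,5-benzodioxepine across C5 and C7.
2. 25 ← tetrahydrochromone 21 (Mitsunobu inversion at C5, then 6,8-acetonide) ← γ-pyrone annulation of the acylketene from dioxinone 9 onto the enol silane of cyclohexanone 17.
3. 17 ← Ferrier carbocyclisation of the D-gluco hex-5-enopyranoside 16 ← SN2 of fluorochromone phenol 6 on diacetone-D-allose triflate 11. This makes the C7–O–C6' ether and carries sugar C2, C3, C4 into C6, C7, C8.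
4. Ring order: aromatic chromone (step 2) → carbocycle (step 11) → γ-pyranone (step 13) → 1,3-dioxane lock (step 16) → bridging dioxepine (step 18).
5. Feature: in the aromatic chromone C7' is para (through C4a') to the C4' carbonyl, so C7'–F is an SNAr site while O6' is a phenol nucleophile. With O6 and O8 tied in a dioxane, O5 and O7 of the carbocycle are syn-diaxial at catechol spacing.

Key step: step 18

**Remarks**

- Abbreviations: Ar = 7-fluoro-4-oxo-2-(2-phenylethyl)-4H-chromen-6-yl; TBS = tert-butyldimethylsilyl; TMS = trimethylsilyl. Chromone numbering (C5–C8 sp3) is used for the tetrahydrochromone and primed numbers for the aromatic chromone.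
- Assumption: the Ferrier carbocyclisation of 16 is taken to follow gluco-configured precedent and give mainly the 5S carbinol (OH cis to O6). Step 14 inverts this centre.
- Compounds 13–16 are drawn as the α-anomer. The β-anomer expected alongside in step 7 loses its anomeric centre in step 11 and can be carried through.

**Route**

Step 1
Reactants: 1 3-fluoro-4-methoxyphenol
Product: 2 1-(4-fluoro-2-hydroxy-5-methoxyphenyl)ethan-1-one
Conditions: AcOH, BF3·OEt2, 90 °C
Reagents that add atoms: acetic acid CC(=O)O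
Why: BF3-promoted C-acylation of the phenol (Fries-type Friedel–Crafts acylation) should go ortho to OH at the unhindered position para to fluorine; no stereocentre is involved.

Step 2
Reactants: 2 1-(4-fluoro-2-hydroxy-5-methoxyphenyl)ethan-1-one; 3 methyl 3-phenylpropanoate
Product: 5 7-fluoro-6-methoxy-2-(2-phenylethyl)-4H-chromen-4-one, via diketone 4 (not isolated)
Conditions: NaH, THF, 65 °C; then conc. HCl, MeOH, 65 °C
Reagents that add atoms: none
Why: Crossed Claisen condensation of the acetophenone dianion with the ester gives diketone 4, which acid cyclodehydrates to the chromone; the fluorine is safe because the ring is an electron-rich phenoxide/enolate in the basic stage.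

Step 3
Reactants: 5 7-fluoro-6-methoxy-2-(2-phenylethyl)-4H-chromen-4-one
Product: 6 7-fluoro-6-hydroxy-2-(2-phenylethyl)-4H-chromen-4-one (ArOH)
Conditions: BBr3, CH2Cl2, −78 °C to 25 °C
Reagents that add atoms: none
Why: BBr3 cleavage of the aryl methyl ether (Lewis acid-assisted SN2 at methyl) should free the C6' phenol without touching the chromone or the C–F bond.

Step 4
Reactants: 7 2,2,6-trimethyl-4H-1,3-dioxin-4-one; 8 4-methoxybenzyl bromide
Product: 9 6-[2-(4-methoxyphenyl)ethyl]-2,2-dimethyl-4H-1,3-dioxin-4-one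
Conditions: LiN(iPr)2, THF/DMPU, −78 °C; then 8, −78 °C to −20 °C
Reagents that add atoms: none
Why: γ-Alkylation of the lithium dienolate of the dioxinone (vinylogous enolate alkylation) with a reactive benzylic bromide installs the 4-methoxyphenethyl chain.

Step 5
Reactants: 10 1,2:5,6-di-O-isopropylidene-α-D-allofuranose
Product: 11 1,2:5,6-di-O-isopropylidene-3-O-(trifluoromethylsulfonyl)-α-D-allofuranose
Conditions: Tf2O, pyridine, CH2Cl2, −10 °C
Reagents that add atoms: triflic anhydride O=S(=O)(OS(=O)(=O)C(F)(F)F)C(F)(F)F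
Why: O-Sulfonylation of the secondary alcohol activates C3 and leaves its allo configuration untouched.

Step 6
Reactants: 11 1,2:5,6-di-O-isopropylidene-3-O-(trifluoromethylsulfonyl)-α-D-allofuranose; 6 7-fluoro-6-hydroxy-2-(2-phenylethyl)-4H-chromen-4-one
Product: 12 3-O-Ar-1,2:5,6-di-O-isopropylidene-α-D-glucofuranose
Conditions: Cs2CO3, DMF, 40 °C
Reagents that add atoms: none
Why: Williamson-type SN2 displacement of the triflate by the caesium phenoxide from the open exo face inverts C3 to the gluco configuration and makes the future C7–O–C6' ether; H4 is syn to the leaving group, which disfavours E2.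

Step 7
Reactants: 12 3-O-Ar-1,2:5,6-di-O-isopropylidene-α-D-glucofuranose
Product: 13 methyl 3-O-Ar-α-D-glucopyranoside
Conditions: HCl (1.25 M in MeOH), 65 °C
Reagents that add atoms: methanol CO
Why: Acid methanolysis removes both acetonides and Fischer glycosidation under thermodynamic control should give the methyl pyranoside (α favoured by the anomeric effect), with C2–C5 unchanged.

Step 8
Reactants: 13 methyl 3-O-Ar-α-D-glucopyranoside
Product: 14 methyl 6-deoxy-6-iodo-3-O-Ar-α-D-glucopyranoside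
Conditions: I2, PPh3, imidazole, THF, 65 °C
Reagents that add atoms: iodine II
Why: Garegg–Samuelsson (Appel-type) iodination is selective for the primary 6-OH over the two secondary hydroxyls.

Step 9
Reactants: 14 methyl 6-deoxy-6-iodo-3-O-Ar-α-D-glucopyranoside
Product: 15 methyl 2,4-di-O-TBS-6-deoxy-6-iodo-3-O-Ar-α-D-glucopyranoside
Conditions: TBSOTf, 2,6-lutidine, CH2Cl2, 0 °C to 25 °C
Reagents that add atoms: tert-butyldimethylsilyl triflate CC(C)(C)[Si](C)(C)OS(=O)(=O)C(F)(F)F
Why: Silyl triflate silylation protects O2 and O4 (future O6 and O8) with groups that survive the carbocyclisation and keep them distinct from O5 later.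

Step 10
Reactants: 15 methyl 2,4-di-O-TBS-6-deoxy-6-iodo-3-O-Ar-α-D-glucopyranoside
Product: 16 methyl 2,4-di-O-TBS-6-deoxy-3-O-Ar-α-D-xylo-hex-5-enopyranoside
Conditions: DBU, THF, 65 °C
Reagents that add atoms: none
Why: E2 dehydroiodination by the non-nucleophilic amidine base gives the exocyclic enol ether needed for carbocyclisation.

Step 11
Reactants: 16 methyl 2,4-di-O-TBS-6-deoxy-3-O-Ar-α-D-xylo-hex-5-enopyranoside
Product: 17 (2S,3R,4S,5S)-3-(ArO)-2,4-bis(TBSO)-5-hydroxycyclohexan-1-one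
Conditions: Hg(OCOCF3)2 (10 mol %), acetone/H2O 4:1, 25 °C
Reagents that add atoms: water O
Why: Ferrier carbocyclisation (oxymercuration of the enol ether, loss of methanol to the 5-keto aldehyde, intramolecular aldol of the mercury enolate) closes the cyclohexanone; by analogy with gluco substrates the new carbinol should form mainly trans to the sugar C3 substituent, that is cis to the future O6 (5S).

Step 12
Reactants: 17 (2S,3R,4S,5S)-3-(ArO)-2,4-bis(TBSO)-5-hydroxycyclohexan-1-one
Product: 18 bis-TMS enol silane of 17 (C1–OTMS on a C1=C6 double bond, 5-OTMS, ring stereocentres as in 17)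
Conditions: TMSOTf, Et3N, CH2Cl2, 0 °C
Reagents that add atoms: trimethylsilyl triflate C[Si](C)(C)OS(=O)(=O)C(F)(F)F
Why: Soft enolisation with silyl triflate and amine silylates the free hydroxyl and should form the enol silane toward the unhindered methylene carbon, away from the α-carbon that carries the bulky silyloxy group, without a free enolate that could expel the β-aryloxy group.

Step 13
Reactants: 18 bis-TMS enol silane of 17; 9 6-[2-(4-methoxyphenyl)ethyl]-2,2-dimethyl-4H-1,3-dioxin-4-one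
Product: 21 (5S,6S,7R,8S)-7-(ArO)-6,8-bis(TBSO)-5-hydroxy-2-[2-(4-methoxyphenyl)ethyl]-5,6,7,8-tetrahydro-4H-chromen-4-one, via acylketene 19 (not isolated), via cycloadduct 20 (not isolated)
Conditions: 9 (2.5 equiv), toluene, 110 °C; then p-toluenesulfonic acid monohydrate (cat.), THF/H2O, 25 °C
Reagents that add atoms: none
Why: Thermal retro-[4+2] of the dioxinone releases acylketene 19, whose hetero-Diels–Alder addition to the electron-rich enol silane gives 20, and acid then expels silanol from the ketal carbon to aromatise to the γ-pyrone and frees the C5 hydroxyl; the two transient centres vanish and C5–C8 are untouched.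

Step 14
Reactants: 21 (5S,6S,7R,8S)-7-(ArO)-6,8-bis(TBSO)-5-hydroxy-2-[2-(4-methoxyphenyl)ethyl]-5,6,7,8-tetrahydro-4H-chromen-4-one
Product: 22 (5R,6S,7R,8S)-7-(ArO)-6,8-bis(TBSO)-2-[2-(4-methoxyphenyl)ethyl]-4-oxo-5,6,7,8-tetrahydro-4H-chromen-5-yl chloroacetate
Conditions: ClCH2CO2H, PPh3, DIAD, toluene, 0 °C to 25 °C
Reagents that add atoms: chloroacetic acid OC(=O)CCl
Why: Mitsunobu esterification, in which chloroacetate attacks the oxyphosphonium ion by SN2, should invert C5 to 5R (O5 trans to O6, cis to O7) and leave O5 masked for the acetal step.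

Step 15
Reactants: 22 (5R,6S,7R,8S)-5-chloroacetate with 6,8-bis(TBSO)
Product: 23 (5R,6S,7R,8S)-7-(ArO)-6,8-dihydroxy-2-[2-(4-methoxyphenyl)ethyl]-4-oxo-5,6,7,8-tetrahydro-4H-chromen-5-yl chloroacetate
Conditions: HF·pyridine, pyridine/THF, 0 °C to 25 °C
Reagents that add atoms: none
Why: Fluoride-driven Si–O cleavage removes both silyl ethers under weakly acidic, non-nucleophilic conditions that spare the chloroacetate and the aryl fluoride.

Step 16
Reactants: 23 (5R,6S,7R,8S)-5-chloroacetate 6,8-diol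
Product: 24 (5R,6S,7R,8S)-7-(ArO)-6,8-O-isopropylidene-2-[2-(4-methoxyphenyl)ethyl]-4-oxo-5,6,7,8-tetrahydro-4H-chromen-5-yl chloroacetate
Conditions: 2,2-dimethoxypropane, pyridinium p-toluenesulfonate (cat.), CH2Cl2, 4 Å MS, 40 °C
Reagents that add atoms: 2,2-dimethoxypropane COC(C)(C)OC
Why: Acid-catalysed transketalisation forms the 1,3-dioxane across the cis-related O6 and O8, the only free hydroxyls, which requires the ring flip that puts all four C–O bonds of the carbocycle axial.

Step 17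
Reactants: 24 6,8-O-isopropylidene 5-chloroacetate
Product: 25 (5R,6S,7R,8S)-7-(ArO)-5-hydroxy-6,8-O-isopropylidene-2-[2-(4-methoxyphenyl)ethyl]-5,6,7,8-tetrahydro-4H-chromen-4-one
Conditions: thiourea, NaHCO3, EtOH/THF, 55 °C
Reagents that add atoms: none
Why: Thiourea dechloroacetylation (S-alkylation, then cyclisation to the aminothiazolone) should release the C5 hydroxyl with retention under near-neutral conditions, with no alkoxide present that could attack the aryl fluoride.

Step 18
Reactants: 25 (5R,6S,7R,8S)-7-(ArO)-5-hydroxy-6,8-O-isopropylidene-2-[2-(4-methoxyphenyl)ethyl]-5,6,7,8-tetrahydro-4H-chromen-4-one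
Product: 26 6,8-O-isopropylidene derivative of the target (O5–C7' and O7–C6' ethers, 5R,6S,7R,8S)
Conditions: Cs2CO3, DMF (0.005 M), 60 °C
Reagents that add atoms: none
Why: Cs2CO3 deprotonates O5–H and the alkoxide adds to C7' ipso to fluorine; the Meisenheimer anion is delocalised through C8' and C4a' onto the para C4' carbonyl and collapses with loss of fluoride. The closest known chemistry is alkoxide SNAr at C7 of 7-fluorochromones and ring-closing SNAr aryl ether formation on acyl-activated fluoroarenes. The seven-membered 1,5-benzodioxepine closes 7-exo-trig at the ipso carbon and spans C5 and C7 of the carbocycle. No stereocentre is created and no C–O bond at C5 is broken, so 5R is retained. Chemoselectivity rests on O5 being the only free hydroxyl (O6 and O8, which would give six-membered benzodioxanes, are tied in the acetonide), and regioselectivity on the phenol oxygen already sitting on C6' and fluorine on C7'. The dioxane also holds O5 and O7 syn-diaxial at about catechol spacing and keeps H8 in the plane of the pyranone, so base should not start a vinylogous E1cB loss of the C7 aryloxide; high dilution suppresses intermolecular substitution.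

Step 19
Reactants: 26 6,8-O-isopropylidene derivative of the target
Product: 27 (+)-4'-methoxyaquisinenone G
Conditions: AcOH/H2O 4:1, 40 °C
Reagents that add atoms: none
Why: Acid-catalysed hydrolysis of the strained 1,3-diaxial acetonide frees the 6,8-diol; mild acid is chosen so that the vinylogous-acetal C5–O–aryl bond is not ionised.

**Compound list**

1 | 3-fluoro-4-methoxyphenol | COc1ccc(O)cc1F | starting material
2 | 1-(4-fluoro-2-hydroxy-5-methoxyphenyl)ethan-1-one | CC(=O)c1cc(OC)c(F)cc1O | intermediate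
3 | methyl 3-phenylpropanoate | COC(=O)CCc1ccccc1 | starting material
4 | 1-(4-fluoro-2-hydroxy-5-methoxyphenyl)-5-phenylpentane-1,3-dione | COc1cc(C(=O)CC(=O)CCc2ccccc2)c(O)cc1F | intermediate
5 | 7-fluoro-6-methoxy-2-(2-phenylethyl)-4H-chromen-4-one | COc1cc2c(=O)cc(CCc3ccccc3)oc2cc1F | intermediate
6 | 7-fluoro-6-hydroxy-2-(2-phenylethyl)-4H-chromen-4-one | Oc1cc2c(=O)cc(CCc3ccccc3)oc2cc1F | intermediate
7 | 2,2,6-trimethyl-4H-1,3-dioxin-4-one | CC1=CC(=O)OC(C)(C)O1 | starting material
8 | 4-methoxybenzyl bromide | COc1ccc(CBr)cc1 | starting material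
9 | 6-[2-(4-methoxyphenyl)ethyl]-2,2-dimethyl-4H-1,3-dioxin-4-one | COc1ccc(CCC2=CC(=O)OC(C)(C)O2)cc1 | intermediate
10 | 1,2:5,6-di-O-isopropylidene-α-D-allofuranose | O1[C@@H]2OC(C)(C)O[C@@H]2[C@H](O)[C@H]1[C@H]3COC(C)(C)O3 | starting material
11 | 1,2:5,6-di-O-isopropylidene-3-O-(trifluoromethylsulfonyl)-α-D-allofuranose | O1[C@@H]2OC(C)(C)O[C@@H]2[C@H](OS(=O)(=O)C(F)(F)F)[C@H]1[C@H]3COC(C)(C)O3 | intermediate
12 | 3-O-Ar-1,2:5,6-di-O-isopropylidene-α-D-glucofuranose | O1[C@@H]2OC(C)(C)O[C@@H]2[C@@H](Oc4cc5c(=O)cc(CCc6ccccc6)oc5cc4F)[C@H]1[C@H]3COC(C)(C)O3 | intermediate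
13 | methyl 3-O-Ar-α-D-glucopyranoside | O1[C@H](OC)[C@H](O)[C@@H](Oc2cc3c(=O)cc(CCc4ccccc4)oc3cc2F)[C@H](O)[C@H]1CO | intermediate
14 | methyl 6-deoxy-6-iodo-3-O-Ar-α-D-glucopyranoside | O1[C@H](OC)[C@H](O)[C@@H](Oc2cc3c(=O)cc(CCc4ccccc4)oc3cc2F)[C@H](O)[C@H]1CI | intermediate
15 | methyl 2,4-di-O-TBS-6-deoxy-6-iodo-3-O-Ar-α-D-glucopyranoside | O1[C@H](OC)[C@H](O[Si](C)(C)C(C)(C)C)[C@@H](Oc2cc3c(=O)cc(CCc4ccccc4)oc3cc2F)[C@H](O[Si](C)(C)C(C)(C)C)[C@H]1CI | intermediate
16 | methyl 2,4-di-O-TBS-6-deoxy-3-O-Ar-α-D-xylo-hex-5-enopyranoside | O1[C@H](OC)[C@H](O[Si](C)(C)C(C)(C)C)[C@@H](Oc2cc3c(=O)cc(CCc4ccccc4)oc3cc2F)[C@H](O[Si](C)(C)C(C)(C)C)C1=C | intermediate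
17 | (2S,3R,4S,5S)-3-(ArO)-2,4-bis(TBSO)-5-hydroxycyclohexan-1-one | O=C1C[C@H](O)[C@H](O[Si](C)(C)C(C)(C)C)[C@@H](Oc2cc3c(=O)cc(CCc4ccccc4)oc3cc2F)[C@@H]1O[Si](C)(C)C(C)(C)C | intermediate
18 | bis-TMS enol silane of 17 (C1–OTMS, C1=C6; 5-OTMS) | C[Si](C)(C)OC1=C[C@H](O[Si](C)(C)C)[C@H](O[Si](C)(C)C(C)(C)C)[C@@H](Oc2cc3c(=O)cc(CCc4ccccc4)oc3cc2F)[C@@H]1O[Si](C)(C)C(C)(C)C | intermediate
19 | 5-(4-methoxyphenyl)-3-oxopent-1-en-1-one (acylketene) | COc1ccc(CCC(=O)C=C=O)cc1 | intermediate
20 | [4+2] cycloadduct: 8a-(trimethylsilyloxy)-4a,5,6,7,8,8a-hexahydro-4H-chromen-4-one carrying 5-OTMS, 6,8-bis(TBSO), 7-OAr and the 2-[2-(4-methoxyphenyl)ethyl] group; C5–C8 as in 18, C4a and C8a not defined | COc1ccc(CCC2=CC(=O)C3C(O2)(O[Si](C)(C)C)[C@@H](O[Si](C)(C)C(C)(C)C)[C@H](Oc4cc5c(=O)cc(CCc6ccccc6)oc5cc4F)[C@@H](O[Si](C)(C)C(C)(C)C)[C@H]3O[Si](C)(C)C)cc1 | intermediate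
21 | (5S,6S,7R,8S)-7-(ArO)-6,8-bis(TBSO)-5-hydroxy-2-[2-(4-methoxyphenyl)ethyl]-5,6,7,8-tetrahydro-4H-chromen-4-one | COc1ccc(CCc2cc(=O)c3c(o2)[C@@H](O[Si](C)(C)C(C)(C)C)[C@H](Oc4cc5c(=O)cc(CCc6ccccc6)oc5cc4F)[C@@H](O[Si](C)(C)C(C)(C)C)[C@H]3O)cc1 | intermediate
22 | (5R,6S,7R,8S)-7-(ArO)-6,8-bis(TBSO)-2-[2-(4-methoxyphenyl)ethyl]-4-oxo-5,6,7,8-tetrahydro-4H-chromen-5-yl chloroacetate | COc1ccc(CCc2cc(=O)c3c(o2)[C@@H](O[Si](C)(C)C(C)(C)C)[C@H](Oc4cc5c(=O)cc(CCc6ccccc6)oc5cc4F)[C@@H](O[Si](C)(C)C(C)(C)C)[C@@H]3OC(=O)CCl)cc1 | intermediate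
23 | (5R,6S,7R,8S)-7-(ArO)-6,8-dihydroxy-2-[2-(4-methoxyphenyl)ethyl]-4-oxo-5,6,7,8-tetrahydro-4H-chromen-5-yl chloroacetate | COc1ccc(CCc2cc(=O)c3c(o2)[C@@H](O)[C@H](Oc4cc5c(=O)cc(CCc6ccccc6)oc5cc4F)[C@@H](O)[C@@H]3OC(=O)CCl)cc1 | intermediate
24 | (5R,6S,7R,8S)-7-(ArO)-6,8-O-isopropylidene-2-[2-(4-methoxyphenyl)ethyl]-4-oxo-5,6,7,8-tetrahydro-4H-chromen-5-yl chloroacetate | COc1ccc(CCc2cc(=O)c3c(o2)[C@H]4OC(C)(C)O[C@@H]([C@@H]3OC(=O)CCl)[C@H]4Oc5cc6c(=O)cc(CCc7ccccc7)oc6cc5F)cc1 | intermediate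
25 | (5R,6S,7R,8S)-7-(ArO)-5-hydroxy-6,8-O-isopropylidene-2-[2-(4-methoxyphenyl)ethyl]-5,6,7,8-tetrahydro-4H-chromen-4-one | COc1ccc(CCc2cc(=O)c3c(o2)[C@H]4OC(C)(C)O[C@@H]([C@@H]3O)[C@H]4Oc5cc6c(=O)cc(CCc7ccccc7)oc6cc5F)cc1 | intermediate
26 | 6,8-O-isopropylidene derivative of the target (O5–C7' and O7–C6' ethers; 5R,6S,7R,8S) | COc1ccc(CCc2cc(=O)c3c(o2)[C@H]4OC(C)(C)O[C@@H]([C@@H]3O8)[C@H]4Oc5cc6c(=O)cc(CCc7ccccc7)oc6cc58)cc1 | intermediate
27 | (+)-4'-methoxyaquisinenone G | COc1ccc(CCc2cc(=O)c3c(o2)[C@@H](O)[C@@H]2Oc4cc5c(=O)cc(CCc6ccccc6)oc5cc4O[C@H]3[C@@H]2O)cc1 | target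

**Step count**

Total: 19 steps. Longest linear sequence: 17 steps (steps 1–3, then 6–19). The sugar line from 10 is 15 steps.

**Steps most likely to fail, each with a fallback**

Step 18 (key ring closure). Within the rigid bicycle the O5 alkoxide may not reach the trajectory perpendicular to the chromone ring at C7'; substitution between molecules would then outrun ring closure and give oligomers. The fallback sets out from 25 and returns at 26, and exchanges the roles of the two termini. Treating 25 with acetohydroxamic acid and K2CO3 in DMSO at 80 °C (intermolecular SNAr followed by Lossen-type release of the phenoxide) should turn C7'–F into C7'–OH and give the C7' phenol F1. Catalytic Sc(OTf)3 in CH2Cl2/MeNO2 over 4 Å MS should then ionise the axial C5 carbinol to the allylic cation stabilised by O1. The phenol, held on the O7 face, can capture it only syn to O7, which gives 26 by dehydrative etherification.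

Step 13 (pyranone annulation). Two processes threaten it: enolisation toward the silyloxy-bearing α-carbon in step 12, which would place the pyranone on the wrong side, and dimerisation of the acylketene outrunning cycloaddition to the hindered enol silane. The fallback sets out from 17 and returns at 21. Silylation of O5 alone (TMSCl, imidazole, CH2Cl2, 0 °C) should give the 5-O-TMS ketone F2. Its boron enolate, formed with (c-C6H11)2BCl and Et3N in Et2O at −78 °C on the methylene side (boron enolisation avoids the alkoxy-bearing α-carbon), is added to 5-(4-methoxyphenyl)pent-2-ynal F3. F3 is made from purchased 1-(but-3-yn-1-yl)-4-methoxybenzene with n-BuLi and then DMF. The aldol gives the propargylic aldol adduct F4 as a mixture at the two new centres, which does not matter. Dess–Martin periodinane buffered with NaHCO3 should give the 2-alkynoyl ketone F5. p-Toluenesulfonic acid monohydrate in THF/H2O then closes the γ-pyrone by 6-endo-dig addition of the enol oxygen to the ynone and removes the TMS ether, giving 21.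

Step 14 (Mitsunobu inversion). E2 loss toward a C5=C6 double bond, or ionisation at the activated carbinol with loss of stereochemical fidelity, may take the place of clean SN2 inversion. The fallback sets out from 21 and returns at 22. Dess–Martin periodinane with NaHCO3 should oxidise 21 to the 5-ketone F6. Reagent-controlled reduction with BH3·SMe2 and (R)-1-methyl-3,3-diphenyltetrahydro-1H,3H-pyrrolo[1,2-c][1,3,2]oxazaborole (the R-configured CBS catalyst, with sp2 C4a acting as the large group) should deliver hydride to the face anti to O7 and give the 5R alcohol F7. Chloroacetic anhydride, pyridine and catalytic 4-(dimethylamino)pyridine then give 22.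

**Further compounds**

F1 | step 18 | (5R,6S,7R,8S)-5-hydroxy-7-{[7-hydroxy-4-oxo-2-(2-phenylethyl)-4H-chromen-6-yl]oxy}-6,8-O-isopropylidene-2-[2-(4-methoxyphenyl)ethyl]-5,6,7,8-tetrahydro-4H-chromen-4-one | COc1ccc(CCc2cc(=O)c3c(o2)[C@H]4OC(C)(C)O[C@@H]([C@@H]3O)[C@H]4Oc5cc6c(=O)cc(CCc7ccccc7)oc6cc5O)cc1
F2 | step 13 | (2S,3R,4R,5S)-3-(ArO)-2,4-bis(TBSO)-5-(trimethylsilyloxy)cyclohexan-1-one | O=C1C[C@H](O[Si](C)(C)C)[C@H](O[Si](C)(C)C(C)(C)C)[C@@H](Oc2cc3c(=O)cc(CCc4ccccc4)oc3cc2F)[C@@H]1O[Si](C)(C)C(C)(C)C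
F3 | step 13 | 5-(4-methoxyphenyl)pent-2-ynal | COc1ccc(CCC#CC=O)cc1
F4 | step 13 | aldol adduct: 2-[1-hydroxy-5-(4-methoxyphenyl)pent-2-yn-1-yl] derivative of F2 (new centres not defined) | COc1ccc(CCC#CC(O)C2C(=O)[C@@H](O[Si](C)(C)C(C)(C)C)[C@H](Oc3cc4c(=O)cc(CCc5ccccc5)oc4cc3F)[C@@H](O[Si](C)(C)C(C)(C)C)[C@H]2O[Si](C)(C)C)cc1
F5 | step 13 | 2-[5-(4-methoxyphenyl)pent-2-ynoyl] derivative of F2 (diketo form drawn) | COc1ccc(CCC#CC(=O)C2C(=O)[C@@H](O[Si](C)(C)C(C)(C)C)[C@H](Oc3cc4c(=O)cc(CCc5ccccc5)oc4cc3F)[C@@H](O[Si](C)(C)C(C)(C)C)[C@H]2O[Si](C)(C)C)cc1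
F6 | step 14 | (6R,7S,8S)-7-(ArO)-6,8-bis(TBSO)-2-[2-(4-methoxyphenyl)ethyl]-7,8-dihydro-4H-chromene-4,5(6H)-dione | COc1ccc(CCc2cc(=O)c3c(o2)[C@@H](O[Si](C)(C)C(C)(C)C)[C@H](Oc4cc5c(=O)cc(CCc6ccccc6)oc5cc4F)[C@@H](O[Si](C)(C)C(C)(C)C)C3=O)cc1
F7 | step 14 | (5R,6S,7R,8S)-7-(ArO)-6,8-bis(TBSO)-5-hydroxy-2-[2-(4-methoxyphenyl)ethyl]-5,6,7,8-tetrahydro-4H-chromen-4-one | COc1ccc(CCc2cc(=O)c3c(o2)[C@@H](O[Si](C)(C)C(C)(C)C)[C@H](Oc4cc5c(=O)cc(CCc6ccccc6)oc5cc4F)[C@@H](O[Si](C)(C)C(C)(C)C)[C@@H]3O)cc1
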